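## The problem

The target **24** is a trans-fused Δ7-octalin. It is numbered here like a drimane: ring A is C1–C5 plus C10, ring B is C5–C10, C11 is the formyl carbon on C9, C12 the ester carbon on C8, and C1′–C4′ the side chain on C4. β is the face of the C10 methyl. In this numbering **24** is 1S,3S,4S,5R,9R,10S: 1α-OH (axial), 3β-Cl (equatorial), 4β-CH3, 4α-side chain, 5α-H, 9β-CHO, 10β-CH3.

- **Ring junction.** The C5–C10 ring fusion is flanked by two quaternary carbons, C4 and C10, whose methyl groups are syn-diaxial on the β face. Ring B carries the ester on the C7=C8 double bond and the formyl group on C9.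
- **Stereocontrol.** C4 and C5 cannot be derived from any other centre and must be set absolutely. Once they are fixed, C10, C9 and C1 can follow by substrate control.
- **C3.** The chloride lies on the β face beside C4, where any reagent approaching C3 runs alongside the axial C4 methyl. Kinetic delivery of chloride to that face is therefore not to be expected, and C3 needs a different form of control.
- **Sensitive groups.** The C9 aldehyde is α to a stereocentre and next to the enoate, so it epimerises and can slip into conjugation. A β-chloro ketone on the way to the C1 carbinol loses HCl with base. The tertiary allylic alcohol ionises in acid. All three must appear late.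
- **Enabling feature.** C4 carries a methyl group and a carbon (C1′) that can be carried as a formyl group, and its neighbour C5 is a methine bearing the C6–C7 arm. This is the α-methyl, formyl and β-carbon of an (E)-2-methyl-2-enal. A 1-amino-3-siloxydiene supplies C3, C2, C1 and C10, so ring A can be closed around C4–C5 by a [4+2] cycloaddition. The cycloaddition leaves a C1 ketone and a C2=C3 alkene for the later work at C10, C3 and C1.

## Retrosynthesis

**Side chain (C2′=C3′).** **24** is cut at the side-chain double bond into the allyl compound **22** and 2-methylbut-3-en-2-ol **23**. Building the tertiary allylic alcohol earlier would expose it to the acid needed at C3 and C11, whereas an allyl group is inert to every later step. The forward reaction must be an (E)-selective cross-metathesis that tolerates a free hydroxyl, an aldehyde and a chloride.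

**C11, C1 and C3 (functional groups of rings A and B).** The aldehyde of **22** is taken back to the dimethyl acetal **21**, the C1 carbinol to ketone **20**, and the C3–Cl bond to enone **19**. This order keeps the epimerisable aldehyde masked until the penultimate step and uses the enone that the ring A construction provides anyway. The forward steps must deliver hydride to C1 from the equatorial side. At C3 they must give the equatorial chloride even though axial attack is the kinetically favoured one.

**Ring B (C7=C8 and C9–C10).** **19** is opened at the ring alkene to the phosphonate aldehyde **18** (from alcohol **17** and PMB ether **16**), and **16** is cut at C9–C10 into the methylated enone **12** and the acceptor **15**. A plain ester aldol closure would have to compete with the enolisable aldehyde, whereas the phosphonate makes C8 the only nucleophile. The acceptor **15** brings C8 with its ester and C9 with its masked formyl group in one piece. This reduces the bicycle to a monocyclic enone and a four-carbon reagent. The forward Michael addition must create the quaternary C10 with the new chain trans to the C5 arm and must set C9.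

**C10 methyl and C4 side-chain stub.** **12** loses its C10 methyl to give **11**. The allyl group of **11** is traced through carbonate **10** and allylic alcohol **9** to the formyl enone **8**, by cutting C1′–C2′ and restoring the C1′ oxygen. Direct allylation cannot make a quaternary C4, so the formyl carbon is kept as C1′ and only deoxygenated. The forward steps need an aldehyde-selective vinyl addition beside an enone and a hydride delivery to the substituted end of an allyl unit.

**Ring A (C3–C4 and C5–C10), the key disconnection.** **8** is cut into enal **5** and diene **6**, with the amino siloxy cycloadduct **7** as the unisolated link. An alkylative construction of C4 would need a separate enantioselective quaternisation, then the C5 centre. The cycloaddition makes both centres and the ring from two achiral partners. The forward reaction needs regiocontrol (C10 to C5, C3 to C4) and control of the enal face.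

**Building blocks.** Enal **5** is cut at its double bond into aldehyde **3** and ylide **4**, and **3** goes back through alcohol **2** to propane-1,3-diol **1**. Acceptor **15** is cut at its double bond into trimethyl phosphonoacetate **13** and 2,2-dimethoxyacetaldehyde **14**.

## Roads not taken

**Alternative 1: late ring expansion.**
- *Cut and key step.* C8 is removed from ring B, leaving the trans-hydrindanone **A1**. In the forward direction a Lewis-acid-promoted diazoacetate homologation of the C9 ketone, with 1,2-shift of the less substituted C7, gives the six-membered β-keto ester **A2**.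
- *Merits.* The ester-bearing C8 arrives in one step. Migration of the secondary C7 rather than the quaternary C10 is the expected regiochemistry. Ring A already carries chloride and protected carbinol.
- *Weak points.* **A2** has oxygen at C9 where the target needs hydrogen and a formyl carbon. That calls for a one-carbon homologation of a hindered, enolised carbonyl next to C10, followed by introduction of C7=C8 and control of C9. All ring A centres, including the difficult C3 chloride, must already be present in **A1**, so the hard problems are moved upstream and not solved. The β-chloro silyl ether also has to survive the Lewis acid.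
- *Comparison.* The expansion itself is probably more dependable than the intermolecular Michael addition used here. The chosen plan sets against this that reagent **15** delivers C8 and C9 with their final substituents and oxidation levels, so no ketone beside C10 has to be turned into CH–CHO.

**Alternative 2: tethered Michael desymmetrisation.**
- *Cut and key step.* C5–C6 is cut inside a lactone. A bifunctional amine–thiourea catalyst adds the tethered malonate of the prochiral dienone **A3** to one enone arm and gives the cis-fused lactone **A4**, with C4 and C5 set.
- *Merits.* The quaternary C4 is created by desymmetrisation, so no bond is made at a congested carbon, and the dienone comes from cheap aromatic material. In enantiocontrol this road is at least as good as a cycloaddition on a trisubstituted enal, and probably better precedented.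
- *Weak points.* The future C4 methyl is a lactone CH2–O carbon that needs a neopentyl deoxygenation. C6 carries an extra ester to be removed. The lactone carbonyl must be brought selectively to the aldehyde level for ring B. These are three or four defunctionalisation steps.
- *Comparison.* The chosen plan sets against the better enantioselectivity precedent that its key step delivers the methyl as a methyl, C1′ as a formyl group and the C6–C7 arm at a usable oxidation level.

**Alternative 3: ring B by Diels–Alder.**
- *Cut and key step.* C9–C10 and C7–C8 are cut. The ring A diene **A5** and the acetylenic aldehyde ester **A6** combine to give the 1,4-cyclohexadiene **A7**.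
- *Merits.* This is the most convergent road. It installs the C8 ester and the C9 formyl carbon in one step, and in step count for ring B it beats the four steps used here.
- *Weak points.* The diene terminus C10 is fully substituted and must bond to the formyl-bearing alkyne carbon. **A7** has its alkenes at C5=C6 and C8=C9, so C5 and C9 are not set. They would need a trans-selective reduction and a deconjugative protonation. Ring A of **A7** has no carbonyl at C1, so there is no handle for the C3 chloride.
- *Comparison.* The chosen plan sets against the higher convergence that C5 is fixed together with C4 in the key step and that the C1 ketone and C2=C3 alkene remain for C10, C3 and C1.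

Key step: step 4

Assumption: the diol catalyst is written as the (R,R)-enantiomer. Induction with the trisubstituted enal **5** is taken to follow the sense known for α-substituted acroleins, and the mirror-image diol would be used if the antipode of **8** were formed.

## Route

Step 1
Reactants: 1 propane-1,3-diol
Product: 2 3-(4-methoxybenzyloxy)propan-1-ol
Conditions: NaH (1 equiv), 4-methoxybenzyl chloride, Bu4NI (cat.), THF, 0 → 23 °C; diol in excess
Reagents that add atoms: 4-methoxybenzyl chloride, COc1ccc(CCl)cc1
Why: Williamson etherification; the excess of the symmetric diol should keep alkylation at one hydroxyl.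

Step 2
Reactants: 2 3-(4-methoxybenzyloxy)propan-1-ol
Product: 3 3-(4-methoxybenzyloxy)propanal
Conditions: TEMPO (10 mol %), PhI(OAc)2, CH2Cl2, 23 °C
Reagents that add atoms: none
Why: Oxoammonium (TEMPO) oxidation of a primary alcohol; the near-neutral medium should avoid β-elimination of the alkoxy aldehyde.

Step 3
Reactants: 3 3-(4-methoxybenzyloxy)propanal; 4 2-(triphenylphosphoranylidene)propanal
Product: 5 (E)-5-(4-methoxybenzyloxy)-2-methylpent-2-enal
Conditions: toluene, 80 °C
Reagents that add atoms: none
Why: Wittig reaction of a stabilised formyl ylide; such ylides should give the (E)-2-methyl enal, the geometry that later fixes C4 relative to C5.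

Step 4
Reactants: 5 (E)-5-(4-methoxybenzyloxy)-2-methylpent-2-enal; 6 (E)-1-(dimethylamino)-3-(tert-butyldimethylsilyloxy)buta-1,3-diene
Product: 8 (1S,6R)-6-[2-(4-methoxybenzyloxy)ethyl]-1-methyl-4-oxocyclohex-2-ene-1-carbaldehyde (C4 and C5 of the target numbering; formyl α, methyl β, H-5 α), via amino siloxy cycloadduct 7 (not isolated)
Conditions: (4R,5R)-2,2-dimethyl-α,α,α′,α′-tetra(1-naphthyl)-1,3-dioxolane-4,5-dimethanol (20 mol %), toluene, −78 → −40 °C; then AcCl, CH2Cl2, −78 °C
Reagents that add atoms: none
Why: This is a normal-demand [4+2] cycloaddition (Diels–Alder) in which the two hydroxyls of the diol hydrogen-bond to the formyl oxygen of 5 and lower its LUMO; the closest known reaction type is the diol-catalysed enantioselective Diels–Alder reaction of 1-amino-3-siloxydienes with α-substituted acroleins. Bond formation is concerted but asynchronous: the nucleophilic CH2 terminus of 6 (C10) leads at the β-carbon of 5 (C5) and the amine-bearing terminus (C3) closes onto the α-carbon (C4), which fixes the regiochemistry. Ring A is closed in one suprafacial–suprafacial [4+2] event through a six-membered, endo-oriented transition state. C4 and C5 are created together: their relative configuration follows from the (E) geometry of 5 (arm cis to the C4 methyl, trans to the formyl group), and their absolute configuration from the enal face left open by the bound diol. The amino-bearing C3 of 7 needs no control, because N-acylation by AcCl expels the amine and chloride removes the silyl group, leaving the C1 enone of 8. The step therefore needs only regio- and face-selectivity; the first is secured by the combined push of the amino and siloxy groups of 6, the second by the single hydrogen-bond acceptor next to the α-carbon.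

Step 5
Reactants: 8 (1S,6R)-6-[2-(4-methoxybenzyloxy)ethyl]-1-methyl-4-oxocyclohex-2-ene-1-carbaldehyde
Product: 9 (4S,5R)-4-(1-hydroxyprop-2-enyl)-5-[2-(4-methoxybenzyloxy)ethyl]-4-methylcyclohex-2-en-1-one (both C1′ epimers)
Conditions: CrCl2 (4 equiv), NiCl2 (2 mol %), vinyl bromide, DMF, 23 °C
Reagents that add atoms: vinyl bromide, C=CBr
Why: Nozaki–Hiyama–Kishi addition; the vinylchromium species adds to aldehydes and leaves ketones and enones alone, which is what the formyl enone needs. The C1′ configuration is irrelevant because the oxygen is removed in step 7.

Step 6
Reactants: 9 (4S,5R)-4-(1-hydroxyprop-2-enyl)-5-[2-(4-methoxybenzyloxy)ethyl]-4-methylcyclohex-2-en-1-one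
Product: 10 methyl carbonate of 9, (4S,5R)-4-[1-(methoxycarbonyloxy)prop-2-enyl]-5-[2-(4-methoxybenzyloxy)ethyl]-4-methylcyclohex-2-en-1-one
Conditions: ClCO2Me, pyridine, DMAP (cat.), CH2Cl2, 0 °C
Reagents that add atoms: methyl chloroformate, COC(=O)Cl
Why: O-acylation of the secondary allylic alcohol; the carbonate is the ionisable group for the palladium step.

Step 7
Reactants: 10 methyl carbonate of 9
Product: 11 (4S,5R)-4-allyl-5-[2-(4-methoxybenzyloxy)ethyl]-4-methylcyclohex-2-en-1-one
Conditions: Pd(OAc)2 (5 mol %), PBu3 (5 mol %), HCO2NH4, dioxane, 100 °C
Reagents that add atoms: none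
Why: Palladium-catalysed formate hydrogenolysis of an allylic carbonate (Tsuji–Mandai reduction): zerovalent palladium ionises the carbonate, formate gives a π-allyl palladium hydride, and hydride is delivered to the more substituted allyl terminus (C1′). This should leave the terminal alkene, that is the allyl group on C4.

Step 8
Reactants: 11 (4S,5R)-4-allyl-5-[2-(4-methoxybenzyloxy)ethyl]-4-methylcyclohex-2-en-1-one
Product: 12 (5R)-4-allyl-5-[2-(4-methoxybenzyloxy)ethyl]-4,6-dimethylcyclohex-2-en-1-one (C4 as in 11; C6, the future C10, as both epimers)
Conditions: LDA, THF, −78 °C; MeI, −78 → −20 °C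
Reagents that add atoms: iodomethane, CI
Why: α′-Alkylation of the kinetic cross-conjugated lithium dienolate; C10 is the only enolisable position because C4 is quaternary. The C10 configuration is erased when the centre is enolised again in step 10.

Step 9
Reactants: 13 trimethyl phosphonoacetate; 14 2,2-dimethoxyacetaldehyde
Product: 15 methyl 2-(dimethoxyphosphoryl)-4,4-dimethoxybut-2-enoate (E/Z mixture)
Conditions: piperidine (cat.), AcOH (cat.), toluene, reflux with azeotropic removal of water
Reagents that add atoms: none
Why: Knoevenagel condensation of a non-enolisable aldehyde with an active methylene compound. The alkene geometry is irrelevant because C8 becomes sp3 and then sp2 again.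

Step 10
Reactants: 12 (5R)-4-allyl-5-[2-(4-methoxybenzyloxy)ethyl]-4,6-dimethylcyclohex-2-en-1-one; 15 methyl 2-(dimethoxyphosphoryl)-4,4-dimethoxybut-2-enoate
Product: 16 Michael adduct: enone 12 bearing at C10, trans to the C5 arm (C10 methyl β), the chain CH[CH(OMe)2]–CH(CO2Me)P(O)(OMe)2; C9 as in 24, C8 as both epimers
Conditions: LDA, THF, −78 → −40 °C; then 15, −78 °C; aq. NH4Cl
Reagents that add atoms: none
Why: Michael addition of the tetrasubstituted lithium dienolate to a doubly activated alkylidene phosphonoacetate, driven by formation of the stabilised phosphonoacetate anion. C10: the acceptor enters on the α face, anti to the pseudoaxial C4 methyl and to the C5 arm, as in alkylations of 5-substituted 6-methylcyclohexenones. C9: in a lithium-bridged transition state the hydrogen of the acceptor takes the crowded position between the C10 methyl and C5 and the bulky C8 terminus sits beside the methyl, which should give the 9β-acetal configuration.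

Step 11
Reactants: 16 Michael adduct
Product: 17 primary alcohol from 16 (C7–OH; the other groups unchanged)
Conditions: DDQ, CH2Cl2/pH 7 buffer, 0 °C
Reagents that add atoms: none
Why: Oxidative cleavage of the 4-methoxybenzyl ether by benzylic hydride abstraction and hydrolysis; the allyl group, enone, acetal and phosphonate should survive the buffered conditions.

Step 12
Reactants: 17 primary alcohol
Product: 18 C7 aldehyde (phosphonoacetate and enone unchanged)
Conditions: Dess–Martin periodinane, NaHCO3, CH2Cl2, 23 °C
Reagents that add atoms: none
Why: Oxidation with a hypervalent iodine reagent under buffered, non-basic conditions, so the phosphonoacetate does not cyclise prematurely or epimerise anything that matters.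

Step 13
Reactants: 18 C7 aldehyde
Product: 19 bicyclic dienone ester: trans-fused; ring A 2-en-1-one with 4α-allyl, 4β-methyl, 10β-methyl; ring B 7-ene with CO2Me on C8 and 9β-CH(OMe)2
Conditions: LiCl, DBU, MeCN, 0 → 23 °C
Reagents that add atoms: none
Why: Intramolecular Horner–Wadsworth–Emmons reaction under Masamune–Roush conditions: the phosphonoacetate carbon (C8) is the only carbanion formed and closes ring B on the C7 aldehyde (6-exo-trig addition, then loss of phosphate). No stereocentre is formed, and C9 and C10 carry no acidic hydrogen.

Step 14
Reactants: 19 bicyclic dienone ester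
Product: 20 3β-chloro-1-ketone (HCl adduct of 19; chlorine equatorial, cis to the C4 methyl)
Conditions: HCl (4 M in dioxane), CH2Cl2, −20 °C, to equilibrium; then Et3N, MeOH, 0 °C, brief; recovered 19 recycled
Reagents that add atoms: hydrogen chloride, Cl
Why: Conjugate addition of HCl to the enone is reversible, so the two C3 epimers interconvert through 19. Axial delivery anti to the C4 methyl forms the 3α-chloride first, but that epimer has its C–Cl bond aligned with the enolate π system and is returned to 19 by the short Et3N treatment (E1cB), whereas the equatorial 3β-chloride is misaligned and should persist. C3 is thus set by equilibration plus stereoelectronic removal of the wrong epimer, not by the facial preference of the addition.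

Step 15
Reactants: 20 3β-chloro-1-ketone
Product: 21 3β-chloro-1α-alcohol (axial hydroxyl; acetal, ester and allyl group unchanged)
Conditions: LiBH(s-Bu)3, THF, −78 °C; then H2O
Reagents that add atoms: none
Why: Ketone reduction with a bulky trialkylborohydride: the axial path is closed by the syn-axial hydrogens on C3, C5 and C9, so hydride should come from the equatorial (β) side and give the axial 1α-alcohol, as with other cyclohexanones next to a quaternary carbon bearing an axial methyl. The enoate and the equatorial chloride should not react at −78 °C.

Step 16
Reactants: 21 3β-chloro-1α-alcohol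
Product: 22 methyl 4α-allyl-3β-chloro-9β-formyl-1α-hydroxy-4β,10β-dimethyl-5α-octal-7-ene-8-carboxylate
Conditions: TFA, H2O, CH2Cl2, 0 °C, brief
Reagents that add atoms: water, O
Why: Acid-catalysed hydrolysis of the dimethyl acetal through the oxocarbenium ion and hemiacetal. Short exposure at 0 °C is meant to keep C9, now α to the aldehyde, from enolising; the chloro alcohol and the allyl group are inert to aqueous acid.

Step 17
Reactants: 22 allyl hydroxy aldehyde; 23 2-methylbut-3-en-2-ol
Product: 24 target, methyl (1S,3S,4S,5R,9R,10S)-3-chloro-9-formyl-1-hydroxy-4-[(E)-4-hydroxy-4-methylpent-2-enyl]-4,10-dimethyl-5α-octal-7-ene-8-carboxylate (numbering of this proposal)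
Conditions: second-generation Hoveyda–Grubbs catalyst RuCl2(=CH-2-(i-PrO)C6H4)(H2IMes) (5 mol %), 23 (10 equiv), CH2Cl2, 40 °C
Reagents that add atoms: none
Why: Olefin cross-metathesis of the allyl group with an excess of a tertiary allylic alcohol, which homodimerises slowly and should give the (E)-alkene. The trisubstituted, ester-conjugated C7=C8 bond does not take part, and the ruthenium carbene tolerates hydroxyl, formyl and chloride groups.

## Compound list

1 | propane-1,3-diol | OCCCO | starting material
2 | 3-(4-methoxybenzyloxy)propan-1-ol | OCCCOCc1ccc(OC)cc1 | intermediate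
3 | 3-(4-methoxybenzyloxy)propanal | O=CCCOCc1ccc(OC)cc1 | intermediate
4 | 2-(triphenylphosphoranylidene)propanal | CC(C=O)=P(c1ccccc1)(c1ccccc1)c1ccccc1 | starting material
5 | (E)-5-(4-methoxybenzyloxy)-2-methylpent-2-enal | O=C/C(C)=C/CCOCc1ccc(OC)cc1 | intermediate
6 | (E)-1-(dimethylamino)-3-(tert-butyldimethylsilyloxy)buta-1,3-diene | CN(C)/C=C/C(=C)O[Si](C)(C)C(C)(C)C | starting material
7 | endo cycloadduct: 4-(tert-butyldimethylsilyloxy)-2-(dimethylamino)-6-[2-(4-methoxybenzyloxy)ethyl]-1-methylcyclohex-3-ene-1-carbaldehyde, amino group cis to formyl, C1 and C6 as in 8 | O=C[C@]1(C)[C@H](N(C)C)C=C(O[Si](C)(C)C(C)(C)C)C[C@H]1CCOCc1ccc(OC)cc1 | intermediate (not isolated)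
8 | (1S,6R)-6-[2-(4-methoxybenzyloxy)ethyl]-1-methyl-4-oxocyclohex-2-ene-1-carbaldehyde | O=C[C@]1(C)C=CC(=O)C[C@H]1CCOCc1ccc(OC)cc1 | intermediate
9 | (4S,5R)-4-(1-hydroxyprop-2-enyl)-5-[2-(4-methoxybenzyloxy)ethyl]-4-methylcyclohex-2-en-1-one, both C1′ epimers | C=CC(O)[C@]1(C)C=CC(=O)C[C@H]1CCOCc1ccc(OC)cc1 | intermediate
10 | (4S,5R)-4-[1-(methoxycarbonyloxy)prop-2-enyl]-5-[2-(4-methoxybenzyloxy)ethyl]-4-methylcyclohex-2-en-1-one, both C1′ epimers | C=CC(OC(=O)OC)[C@]1(C)C=CC(=O)C[C@H]1CCOCc1ccc(OC)cc1 | intermediate
11 | (4S,5R)-4-allyl-5-[2-(4-methoxybenzyloxy)ethyl]-4-methylcyclohex-2-en-1-one | C=CC[C@]1(C)C=CC(=O)C[C@H]1CCOCc1ccc(OC)cc1 | intermediate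
12 | (5R)-4-allyl-5-[2-(4-methoxybenzyloxy)ethyl]-4,6-dimethylcyclohex-2-en-1-one, C4 as in 11, C6 both epimers | C=CC[C@]1(C)C=CC(=O)C(C)[C@H]1CCOCc1ccc(OC)cc1 | intermediate
13 | trimethyl phosphonoacetate | COC(=O)CP(=O)(OC)OC | starting material
14 | 2,2-dimethoxyacetaldehyde | COC(OC)C=O | starting material
15 | methyl 2-(dimethoxyphosphoryl)-4,4-dimethoxybut-2-enoate, E/Z mixture | COC(=O)C(=CC(OC)OC)P(=O)(OC)OC | intermediate
16 | Michael adduct: 12 with C10 quaternary (methyl β; chain CH[CH(OMe)2]CH(CO2Me)P(O)(OMe)2 α), C9 as in 24, C8 both epimers | C=CC[C@]1(C)C=CC(=O)[C@](C)([C@@H](C(OC)OC)C(C(=O)OC)P(=O)(OC)OC)[C@H]1CCOCc1ccc(OC)cc1 | intermediate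
17 | primary alcohol from 16 (C7–OH) | C=CC[C@]1(C)C=CC(=O)[C@](C)([C@@H](C(OC)OC)C(C(=O)OC)P(=O)(OC)OC)[C@H]1CCO | intermediate
18 | C7 aldehyde from 17 | C=CC[C@]1(C)C=CC(=O)[C@](C)([C@@H](C(OC)OC)C(C(=O)OC)P(=O)(OC)OC)[C@H]1CC=O | intermediate
19 | methyl 4α-allyl-9β-(dimethoxymethyl)-4β,10β-dimethyl-1-oxo-5α-octala-2,7-diene-8-carboxylate | COC(=O)C1=CC[C@H]2[C@](C)(CC=C)C=CC(=O)[C@]2(C)[C@H]1C(OC)OC | intermediate
20 | methyl 4α-allyl-3β-chloro-9β-(dimethoxymethyl)-4β,10β-dimethyl-1-oxo-5α-octal-7-ene-8-carboxylate | COC(=O)C1=CC[C@H]2[C@](C)(CC=C)[C@@H](Cl)CC(=O)[C@]2(C)[C@H]1C(OC)OC | intermediate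
21 | methyl 4α-allyl-3β-chloro-9β-(dimethoxymethyl)-1α-hydroxy-4β,10β-dimethyl-5α-octal-7-ene-8-carboxylate | COC(=O)C1=CC[C@H]2[C@](C)(CC=C)[C@@H](Cl)C[C@H](O)[C@]2(C)[C@H]1C(OC)OC | intermediate
22 | methyl 4α-allyl-3β-chloro-9β-formyl-1α-hydroxy-4β,10β-dimethyl-5α-octal-7-ene-8-carboxylate | COC(=O)C1=CC[C@H]2[C@](C)(CC=C)[C@@H](Cl)C[C@H](O)[C@]2(C)[C@H]1C=O | intermediate
23 | 2-methylbut-3-en-2-ol | CC(C)(O)C=C | starting material
24 | methyl (1S,3S,4S,5R,9R,10S)-3-chloro-9-formyl-1-hydroxy-4-[(E)-4-hydroxy-4-methylpent-2-enyl]-4,10-dimethyl-5α-octal-7-ene-8-carboxylate | COC(=O)C1=CC[C@H]2[C@](C)(C/C=C/C(C)(C)O)[C@@H](Cl)C[C@H](O)[C@]2(C)[C@H]1C=O | target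

## Step count and least certain steps

Total: 17 steps. Longest linear sequence: 16 steps (steps 1–8 and 10–17; step 9 is a one-step branch).

**Step 4 (key step).**
- *What may go wrong.* Slow cycloaddition and eroded enantioface discrimination. The β-substituent makes **5** a much poorer dienophile than the α-substituted acroleins for which diol catalysis is established, so decomposition of **6** and an uncatalysed, unselective pathway can compete at the temperatures needed.
- *Fallback.* Stereocontrol is moved from the catalyst to an auxiliary on the diene. Starting from **5**, the diene **6** is replaced by 1-[(2R,5R)-2,5-diphenylpyrrolidin-1-yl]-3-(tert-butyldimethylsilyloxy)buta-1,3-diene F1 (or its enantiomer, whichever matches **8**). A thermal cycloaddition without catalyst gives the cycloadduct F2, in which the C2-symmetric amine shields one diene face. Treatment with HF in MeCN removes the amine and the silyl group, and the sequence comes back to the route at **8**.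

**Step 14.**
- *What may go wrong.* An unfavourable C3 equilibrium and poor discrimination in the elimination. Chloride is delivered kinetically from the α face, and the equatorial preference of chlorine beside the quaternary C4 is small, so the 3β-epimer may be the minor component at any time and both epimers may lose HCl with Et3N at comparable rates. HCl can also ionise the C11 acetal.
- *Fallback.* The discrimination is moved to the alcohol stage, where it rests on an anti-periplanar E2 requirement. Starting from **20** obtained as a mixture with its C3 epimer, the mixture is reduced as in step 15 to **21** and the 3α-chloro-1α-alcohol F7. Heating with DBU in toluene eliminates HCl only from F7, whose axial chlorine has H-2 anti-periplanar, and gives the allylic alcohol F8. The equatorial chloride **21** has no such hydrogen and is carried on. F8 is oxidised with MnO2 to enone **19** and recycled. The fallback comes back at **21** and, for the recycled part, at **19**.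

**Step 10.**
- *What may go wrong.* Poor relative stereocontrol at C9, and a slow addition because a quaternary and a tertiary carbon are joined. The two lithium-bridged arrangements differ only in which neighbour of C10 faces the acceptor terminus. A second, intramolecular Michael addition of the phosphonoacetate anion to C3 of the enone can also intervene.
- *Fallback.* C9 is corrected at the end by kinetic protonation and no longer set in the addition. Steps 10–16 are run on the mixture, and the fallback sets out from **22** containing its C9 epimer F5. TMSOTf and Et3N convert both epimers into the same bis(trimethylsilyl) dienol ether F6, in which C9 is trigonal. Desilylation with HF·pyridine at −78 °C protonates C9 from the open α face, anti to the C10 methyl, and frees the C1 hydroxyl. The fallback comes back at **22**.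

**Step 7.**
- *What may go wrong.* Hydride transfer to the wrong allyl terminus, or conjugate reduction of the enone. The π-allyl unit is attached to the quaternary C4, which may divert hydride to the unhindered terminus and give the internal alkene.
- *Fallback.* The allyl group is built by two one-carbon olefinations, so no allyl–palladium species is involved. Starting from **8**, Wittig reaction with methoxymethylenetriphenylphosphorane gives the enol ether F3. Mild aqueous acid gives the homologous aldehyde F4. Methylenation with methylenetriphenylphosphorane at low temperature, where the aldehyde reacts before the enone, comes back to the route at **11**.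

## Further compounds

F1 | step 4 | 1-[(2R,5R)-2,5-diphenylpyrrolidin-1-yl]-3-(tert-butyldimethylsilyloxy)buta-1,3-diene | C=C(O[Si](C)(C)C(C)(C)C)/C=C/N1[C@@H](c2ccccc2)CC[C@@H]1c1ccccc1
F2 | step 4 | cycloadduct of 5 and F1: 4-(tert-butyldimethylsilyloxy)-2-[(2R,5R)-2,5-diphenylpyrrolidin-1-yl]-6-[2-(4-methoxybenzyloxy)ethyl]-1-methylcyclohex-3-ene-1-carbaldehyde, C1 and C6 as in 8 | O=C[C@]1(C)[C@H](N2[C@@H](c3ccccc3)CC[C@@H]2c2ccccc2)C=C(O[Si](C)(C)C(C)(C)C)C[C@H]1CCOCc1ccc(OC)cc1
F3 | step 7 | (4S,5R)-4-(2-methoxyethenyl)-5-[2-(4-methoxybenzyloxy)ethyl]-4-methylcyclohex-2-en-1-one, E/Z mixture | COC=C[C@]1(C)C=CC(=O)C[C@H]1CCOCc1ccc(OC)cc1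
F4 | step 7 | 2-{(1S,6R)-6-[2-(4-methoxybenzyloxy)ethyl]-1-methyl-4-oxocyclohex-2-en-1-yl}acetaldehyde | O=CC[C@]1(C)C=CC(=O)C[C@H]1CCOCc1ccc(OC)cc1
F5 | step 10 | C9 epimer of 22 (9α-formyl) | COC(=O)C1=CC[C@H]2[C@](C)(CC=C)[C@@H](Cl)C[C@H](O)[C@]2(C)[C@@H]1C=O
F6 | step 10 | bis(trimethylsilyl) dienol ether of 22: 1α-trimethylsilyloxy, C9=C11 enol trimethylsilyl ether | COC(=O)C1=CC[C@H]2[C@](C)(CC=C)[C@@H](Cl)C[C@H](O[Si](C)(C)C)[C@]2(C)C1=CO[Si](C)(C)C
F7 | step 14 | C3 epimer of 21 (3α-chloro-1α-alcohol) | COC(=O)C1=CC[C@H]2[C@](C)(CC=C)[C@H](Cl)C[C@H](O)[C@]2(C)[C@H]1C(OC)OC
F8 | step 14 | methyl 4α-allyl-9β-(dimethoxymethyl)-1α-hydroxy-4β,10β-dimethyl-5α-octala-2,7-diene-8-carboxylate | COC(=O)C1=CC[C@H]2[C@](C)(CC=C)C=C[C@H](O)[C@]2(C)[C@H]1C(OC)OC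
A1 | alternative 1 | trans-hydrindanone with C9 ketone, 4α-allyl, 3β-chloro, 1α-silyloxy, 4β,10β-dimethyl | O=C1CC[C@H]2[C@](C)(CC=C)[C@@H](Cl)C[C@H](O[Si](C)(C)C(C)(C)C)[C@]12C
A2 | alternative 1 | ring-expanded decalin β-keto ester, drawn as its enol | COC(=O)C=1CC[C@H]2[C@](C)(CC=C)[C@@H](Cl)C[C@H](O[Si](C)(C)C(C)(C)C)[C@]2(C)C=1O
A3 | alternative 2 | (1-allyl-4-oxocyclohexa-2,5-dien-1-yl)methyl methyl malonate | C=CCC1(COC(=O)CC(=O)OC)C=CC(=O)C=C1
A4 | alternative 2 | cis-fused lactone enone with C4 and C5 set | C=CC[C@]12C=CC(=O)C[C@H]1[C@H](C(=O)OC)C(=O)OC2
A5 | alternative 3 | ring A diene: 1-vinylcyclohexene with C10 methyl, C1 silyloxy, C4 methyl and 2,2-dimethoxyethyl | C=CC1=C(C)[C@H](O[Si](C)(C)C(C)(C)C)CC[C@@]1(C)CC(OC)OC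
A6 | alternative 3 | methyl 4-oxobut-2-ynoate | COC(=O)C#CC=O
A7 | alternative 3 | bicyclic 5,8-diene with C9 formyl, C8 ester and quaternary C10 | COC(=O)C1=C(C=O)[C@@]2(C)[C@H](O[Si](C)(C)C(C)(C)C)CC[C@@](C)(CC(OC)OC)C2=CC1
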